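The eleven-membered carbocycle is disconnected at the CH2–CH2 bond between C11, the carbon α to the methylidene-bearing ring carbon C1 (carried as a ketone), and C10, the allylic CH2 of the ring C8(CH3)=C9H olefin: an enolate–π-allyl pairing. Both partners are stored in a thirteen-membered allylic β-keto lactone, closed by olefin metathesis as an E/Z mixture. Palladium(0) then ionises the allylic ester, CO2 is lost, and the enolate recloses on C10: a two-atom ring contraction that forms the C10–C11 bond and funnels both olefin isomers into the (E,E)-cycloundecadienone. Asymmetric methallylation sets the carbinol centre C6; methylenation and desilylation finish.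

Key step: step 9

Numbering used below (ring carbons of the target): C1 bears the exocyclic CH2; C2=C3 is the disubstituted olefin; C4 is the gem-dimethyl carbon; C5 is CH2; C6 is the carbinol carbon; C7 is CH2; C8(CH3)=C9H is the trisubstituted olefin; C10 and C11 are CH2.

Assumption: diethyl chlorophosphate, tributyl(2-methylallyl)stannane and (S)-BINOL are taken as commercial, and the (S)-BINOL–titanium catalyst is taken to deliver the allyl unit to the Si face of this unbranched aldehyde, as it does for other aldehydes of this type.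

Step 1
Reactants: 1 2,2,6-trimethyl-4H-1,3-dioxin-4-one; 2 diethyl chlorophosphate
Product: 3 diethyl [(2,2-dimethyl-4-oxo-4H-1,3-dioxin-6-yl)methyl]phosphonate
Conditions: LDA (2.1 equiv), THF, −78 °C; then 2, −78 → 0 °C; aq NH4Cl
Reagents that add atoms: diethyl chlorophosphate 2, CCOP(=O)(Cl)OCC
Why: C-phosphorylation of a vinylogous ester dienolate: LDA deprotonates the 6-methyl group, the extended dienolate is phosphorylated at that terminal carbon, and the second equivalent of base takes up the more acidic product so that it does not quench unreacted dienolate.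

Step 2
Reactants: 3 diethyl [(2,2-dimethyl-4-oxo-4H-1,3-dioxin-6-yl)methyl]phosphonate; 4 2,2-dimethylpent-4-enal
Product: 5 6-[(1E)-3,3-dimethylhexa-1,5-dien-1-yl]-2,2-dimethyl-4H-1,3-dioxin-4-one
Conditions: LiHMDS, THF, −78 °C; then 4, −78 °C → rt
Reagents that add atoms: none
Why: Horner–Wadsworth–Emmons olefination: the lithiated stabilised phosphonate adds to the non-enolisable α-quaternary aldehyde, and the bulky neopentyl-type substituent should enforce the E-olefin (C2=C3).

Step 3
Reactants: 5 6-[(1E)-3,3-dimethylhexa-1,5-dien-1-yl]-2,2-dimethyl-4H-1,3-dioxin-4-one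
Product: 6 (4E)-5-(2,2-dimethyl-4-oxo-4H-1,3-dioxin-6-yl)-3,3-dimethylpent-4-enal
Conditions: OsO4 (2 mol %), NaIO4 (4 equiv), 2,6-lutidine, dioxane/H2O 3:1, rt
Reagents that add atoms: osmium tetroxide (catalytic oxygen transfer), O=[Os](=O)(=O)=O; sodium periodate (terminal oxidant), [Na+].[O-]I(=O)(=O)=O; water, O
Why: Lemieux–Johnson oxidative cleavage: OsO4 should dihydroxylate the isolated, unhindered terminal alkene much faster than the electron-poor dienyl dioxinone, whose distal double bond is also shielded by the adjacent quaternary carbon, and periodate cleaves the diol to the C6 aldehyde.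

Step 4
Reactants: 6 (4E)-5-(2,2-dimethyl-4-oxo-4H-1,3-dioxin-6-yl)-3,3-dimethylpent-4-enal; 7 tributyl(2-methylprop-2-en-1-yl)stannane
Product: 8 6-[(1E,5S)-5-hydroxy-3,3,7-trimethylocta-1,7-dien-1-yl]-2,2-dimethyl-4H-1,3-dioxin-4-one
Conditions: (S)-BINOL (20 mol %), Ti(OiPr)4 (10 mol %), 4 Å MS, CH2Cl2, −20 °C; aq NaHCO3
Reagents that add atoms: tributyl(2-methylprop-2-en-1-yl)stannane 7, C=C(C)C[Sn](CCCC)(CCCC)CCCC
Why: Keck catalytic asymmetric methallylation: the (S)-BINOL–titanium Lewis acid activates only the aldehyde and directs the methallyl group to its Si face, which sets C6 as S under catalyst control (the substrate has no other stereocentre).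

Step 5
Reactants: 9 3-hydroxy-4-methoxybenzoic acid (isovanillic acid); 10 tert-butyldimethylsilyl chloride
Product: 12 3-[(tert-butyldimethylsilyl)oxy]-4-methoxybenzoic acid, via bis-silylated ester 11 (not isolated)
Conditions: TBSCl (2.4 equiv), imidazole (5 equiv), DMF, rt; then AcOH/THF/H2O 3:1:1, rt
Reagents that add atoms: tert-butyldimethylsilyl chloride 10, CC(C)(C)[Si](C)(C)Cl
Why: Silylation followed by selective solvolysis: TBSCl/imidazole silylates both the phenol and the acid, and the silyl ester, far more labile than the aryl silyl ether, should be hydrolysed alone by dilute aqueous acetic acid.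

Step 6
Reactants: 8 6-[(1E,5S)-5-hydroxy-3,3,7-trimethylocta-1,7-dien-1-yl]-2,2-dimethyl-4H-1,3-dioxin-4-one; 12 3-[(tert-butyldimethylsilyl)oxy]-4-methoxybenzoic acid
Product: 13 (1E,5S)-1-(2,2-dimethyl-4-oxo-4H-1,3-dioxin-6-yl)-3,3,7-trimethylocta-1,7-dien-5-yl 3-[(tert-butyldimethylsilyl)oxy]-4-methoxybenzoate
Conditions: EDC·HCl, DMAP, CH2Cl2, 0 °C → rt
Reagents that add atoms: none
Why: Steglich esterification (carbodiimide/DMAP acyl transfer): the carbinol C–O bond is not broken, so C6 keeps its S configuration, and the aroyl group serves from here on as the protecting group of the C6 oxygen.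

Step 7
Reactants: 13 (1E,5S)-1-(2,2-dimethyl-4-oxo-4H-1,3-dioxin-6-yl)-3,3,7-trimethylocta-1,7-dien-5-yl 3-[(tert-butyldimethylsilyl)oxy]-4-methoxybenzoate; 14 prop-2-en-1-ol (allyl alcohol)
Product: 16 prop-2-en-1-yl (4E,8S)-8-({3-[(tert-butyldimethylsilyl)oxy]-4-methoxybenzoyl}oxy)-6,6,10-trimethyl-3-oxoundeca-4,10-dienoate, via acylketene 15 (not isolated)
Conditions: allyl alcohol (10 equiv), toluene, 110 °C
Reagents that add atoms: prop-2-en-1-ol 14, C=CCO
Why: Thermal retro-[4+2] fragmentation of the dioxinone to acetone and an acylketene, which the excess primary alcohol should capture faster than it can dimerise, giving the allyl β-keto ester without base or coupling reagent.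

Step 8
Reactants: 16 prop-2-en-1-yl (4E,8S)-8-({3-[(tert-butyldimethylsilyl)oxy]-4-methoxybenzoyl}oxy)-6,6,10-trimethyl-3-oxoundeca-4,10-dienoate
Product: 17 (5E,9S)-7,7,11-trimethyl-2,4-dioxo-1-oxacyclotrideca-5,11-dien-9-yl 3-[(tert-butyldimethylsilyl)oxy]-4-methoxybenzoate (11E/11Z mixture)
Conditions: Grubbs II (10 mol %), toluene, 80 °C, 1 mM, slow addition, Ar sparge
Reagents that add atoms: none
Why: Ring-closing olefin metathesis: only the allyl ester and methallyl termini are metathesis-active (the enone olefin is electron-poor and flanked by a quaternary carbon), the thirteen-membered ring is unstrained, and the E/Z ratio of the new C8=C9 bond is left open because the next step erases it.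

Step 9
Reactants: 17 (5E,9S)-7,7,11-trimethyl-2,4-dioxo-1-oxacyclotrideca-5,11-dien-9-yl 3-[(tert-butyldimethylsilyl)oxy]-4-methoxybenzoate (11E/11Z mixture)
Product: 18 (1S,3E,8E)-3,10,10-trimethyl-7-oxocycloundeca-3,8-dien-1-yl 3-[(tert-butyldimethylsilyl)oxy]-4-methoxybenzoate
Conditions: Pd(PPh3)4 (10 mol %), THF, 50 °C, 17 added slowly to 2 mM
Reagents that add atoms: none
Why: Pd(0) ionises the allylic C10–O bond of the lactone, the resulting β-keto carboxylate loses CO2, and the site-specific enolate (C11=C1–O⁻, cross-conjugated with the C2=C3 enone) recombines with the tethered π-allyl cation at its primary terminus C10, so the O–C(=O) unit of the thirteen-membered ring is excised and the C10–C11 bond of the eleven-membered ring is made in the same operation. The closest known reaction type is the Tsuji (palladium-Carroll) decarboxylative allylation of allyl β-keto esters, here run on a cyclic ester so that it becomes a two-atom ring contraction. The eleven-membered ring is closed by C-attack of the enolate on the distal, primary allyl terminus (olefin endocyclic) rather than on the tertiary proximal terminus C8, which would give a strained nine-membered ring with a quaternary centre; O-allylation is reversible under Pd(0) and should drain to the C–C product. No stereocentre is formed, and C6 is untouched because its ester is homoallylic and cannot be ionised. The step needs E geometry at C8=C9 from an E/Z lactone mixture: both isomers give π-allyl complexes that can interconvert by η3–η1–η3 isomerisation at C8 before the slow ring closure, and the complex with the ring chain syn and the methyl anti is the less strained one and leads to the E olefin. Cyclisation must outrun oligomerisation and β-hydride loss from the allyl unit, which the contact ion pair between enolate and allyl in THF at high dilution should secure.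

Step 10
Reactants: 18 (1S,3E,8E)-3,10,10-trimethyl-7-oxocycloundeca-3,8-dien-1-yl 3-[(tert-butyldimethylsilyl)oxy]-4-methoxybenzoate; 19 methyltriphenylphosphonium bromide
Product: 20 (1S,3E,8E)-3,10,10-trimethyl-7-methylidenecycloundeca-3,8-dien-1-yl 3-[(tert-butyldimethylsilyl)oxy]-4-methoxybenzoate
Conditions: Ph3PCH3Br (3 equiv), KHMDS (2.8 equiv), THF, 0 °C; then 18, 0 °C → rt
Reagents that add atoms: methyltriphenylphosphonium bromide 19, C[P+](c1ccccc1)(c1ccccc1)c1ccccc1.[Br-]
Why: Wittig methylenation: the unstabilised ylide should add 1,2 to the ketone of the hindered enone much faster than to the alkyl benzoate, and a slight deficit of base relative to phosphonium salt keeps free amide away from the ester and the aryl silyl ether.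

Step 11
Reactants: 20 (1S,3E,8E)-3,10,10-trimethyl-7-methylidenecycloundeca-3,8-dien-1-yl 3-[(tert-butyldimethylsilyl)oxy]-4-methoxybenzoate
Product: 21 (1S,3E,8E)-3,10,10-trimethyl-7-methylidenecycloundeca-3,8-dien-1-yl 3-hydroxy-4-methoxybenzoate
Conditions: TBAF (1.1 equiv), AcOH (1.2 equiv), THF, 0 °C
Reagents that add atoms: none
Why: Fluoride-induced cleavage of the aryl silyl ether (Si–F bond formation), buffered with acetic acid so that the phenoxide is protonated at once and the secondary benzoate is not attacked.

Compound list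
1 | 2,2,6-trimethyl-4H-1,3-dioxin-4-one | CC1=CC(=O)OC(C)(C)O1 | starting material
2 | diethyl chlorophosphate | CCOP(=O)(Cl)OCC | starting material
3 | diethyl [(2,2-dimethyl-4-oxo-4H-1,3-dioxin-6-yl)methyl]phosphonate | CCOP(=O)(CC1=CC(=O)OC(C)(C)O1)OCC | intermediate
4 | 2,2-dimethylpent-4-enal | C=CCC(C)(C)C=O | starting material
5 | 6-[(1E)-3,3-dimethylhexa-1,5-dien-1-yl]-2,2-dimethyl-4H-1,3-dioxin-4-one | C=CCC(C)(C)/C=C/C1=CC(=O)OC(C)(C)O1 | intermediate
6 | (4E)-5-(2,2-dimethyl-4-oxo-4H-1,3-dioxin-6-yl)-3,3-dimethylpent-4-enal | O=CCC(C)(C)/C=C/C1=CC(=O)OC(C)(C)O1 | intermediate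
7 | tributyl(2-methylprop-2-en-1-yl)stannane | C=C(C)C[Sn](CCCC)(CCCC)CCCC | starting material
8 | 6-[(1E,5S)-5-hydroxy-3,3,7-trimethylocta-1,7-dien-1-yl]-2,2-dimethyl-4H-1,3-dioxin-4-one | CC1(C)OC(=O)C=C(/C=C/C(C)(C)C[C@@H](O)CC(C)=C)O1 | intermediate
9 | 3-hydroxy-4-methoxybenzoic acid (isovanillic acid) | COc1ccc(C(=O)O)cc1O | starting material
10 | tert-butyldimethylsilyl chloride | CC(C)(C)[Si](C)(C)Cl | starting material
11 | tert-butyldimethylsilyl 3-[(tert-butyldimethylsilyl)oxy]-4-methoxybenzoate (not isolated) | COc1ccc(C(=O)O[Si](C)(C)C(C)(C)C)cc1O[Si](C)(C)C(C)(C)C | intermediate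
12 | 3-[(tert-butyldimethylsilyl)oxy]-4-methoxybenzoic acid | COc1ccc(C(=O)O)cc1O[Si](C)(C)C(C)(C)C | intermediate
13 | (1E,5S)-1-(2,2-dimethyl-4-oxo-4H-1,3-dioxin-6-yl)-3,3,7-trimethylocta-1,7-dien-5-yl 3-[(tert-butyldimethylsilyl)oxy]-4-methoxybenzoate | CC1(C)OC(=O)C=C(/C=C/C(C)(C)C[C@@H](OC(=O)c2ccc(OC)c(O[Si](C)(C)C(C)(C)C)c2)CC(C)=C)O1 | intermediate
14 | prop-2-en-1-ol (allyl alcohol) | C=CCO | starting material
15 | (4E,8S)-6,6,10-trimethyl-1,3-dioxoundeca-1,4,10-trien-8-yl 3-[(tert-butyldimethylsilyl)oxy]-4-methoxybenzoate (acylketene, not isolated) | O=C=CC(=O)/C=C/C(C)(C)C[C@@H](OC(=O)c1ccc(OC)c(O[Si](C)(C)C(C)(C)C)c1)CC(C)=C | intermediate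
16 | prop-2-en-1-yl (4E,8S)-8-({3-[(tert-butyldimethylsilyl)oxy]-4-methoxybenzoyl}oxy)-6,6,10-trimethyl-3-oxoundeca-4,10-dienoate | C=CCOC(=O)CC(=O)/C=C/C(C)(C)C[C@@H](OC(=O)c1ccc(OC)c(O[Si](C)(C)C(C)(C)C)c1)CC(C)=C | intermediate
17 | (5E,9S)-7,7,11-trimethyl-2,4-dioxo-1-oxacyclotrideca-5,11-dien-9-yl 3-[(tert-butyldimethylsilyl)oxy]-4-methoxybenzoate, 11E/11Z mixture (the C8=C9 bond is written without geometry on purpose) | O=C1CC(=O)/C=C/C(C)(C)C[C@@H](OC(=O)c2ccc(OC)c(O[Si](C)(C)C(C)(C)C)c2)CC(C)=CCO1 | intermediate
18 | (1S,3E,8E)-3,10,10-trimethyl-7-oxocycloundeca-3,8-dien-1-yl 3-[(tert-butyldimethylsilyl)oxy]-4-methoxybenzoate | O=C1/C=C/C(C)(C)C[C@@H](OC(=O)c2ccc(OC)c(O[Si](C)(C)C(C)(C)C)c2)C/C(C)=C/CC1 | intermediate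
19 | methyltriphenylphosphonium bromide | C[P+](c1ccccc1)(c1ccccc1)c1ccccc1.[Br-] | starting material
20 | (1S,3E,8E)-3,10,10-trimethyl-7-methylidenecycloundeca-3,8-dien-1-yl 3-[(tert-butyldimethylsilyl)oxy]-4-methoxybenzoate | C=C1/C=C/C(C)(C)C[C@@H](OC(=O)c2ccc(OC)c(O[Si](C)(C)C(C)(C)C)c2)C/C(C)=C/CC1 | intermediate
21 | (1S,3E,8E)-3,10,10-trimethyl-7-methylidenecycloundeca-3,8-dien-1-yl 3-hydroxy-4-methoxybenzoate | C=C1/C=C/C(C)(C)C[C@@H](OC(=O)c2ccc(OC)c(O)c2)C/C(C)=C/CC1 | target

Total step count: 11.
Longest linear sequence: 10 steps (steps 1–4 and 6–11, from 1 to 21); step 5 is a one-step side branch.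

Steps most likely to fail

Step 9. After ionisation the tethered π-allyl/enolate pair may not reclose to the eleven-membered ring. The likely processes are β-hydride loss from the allyl unit to a diene, intermolecular allylation giving oligomers, or incomplete syn/anti equilibration that carries Z geometry into the product. The fallback inverts the order of CO2 loss and ring formation and sets out from 16. Treating the open-chain allyl ester 16 with Pd(PPh3)4 in THF at rt, a decarboxylative allylation that is routine on a simple allyl β-keto ester, should give the allyl ketone (6E,10S)-8,8,12-trimethyl-5-oxotrideca-1,6,12-trien-10-yl 3-[(tert-butyldimethylsilyl)oxy]-4-methoxybenzoate F1. Ring-closing metathesis of F1 (Hoveyda–Grubbs II, toluene, 80 °C, 0.5 mM) between its monosubstituted and 1,1-disubstituted olefins would then close the cycloundecadienone directly and comes back to the route at 18. The price is that the C8=C9 geometry is then under kinetic control, so the E isomer would have to be separated.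

Step 8. The ruthenium carbene may be sequestered by the chelating β-keto ester or the allyl ester carbonyl, and oligomerisation may compete with closure onto the hindered 1,1-disubstituted olefin. The fallback closes the thirteen-membered ring at the C–O bond instead and sets out from 13. Cross-metathesis of the methallyl group of 13 with (Z)-but-2-ene-1,4-diol (Grubbs II, CH2Cl2, 40 °C), with the β-keto ester still masked as the dioxinone, should give the allylic alcohol (1E,5S)-1-(2,2-dimethyl-4-oxo-4H-1,3-dioxin-6-yl)-9-hydroxy-3,3,7-trimethylnona-1,7-dien-5-yl 3-[(tert-butyldimethylsilyl)oxy]-4-methoxybenzoate F2, of which either olefin geometry serves. Heating F2 in toluene at 110 °C and 0.5 mM would release acetone and the acylketene (4E,8S)-12-hydroxy-6,6,10-trimethyl-1,3-dioxododeca-1,4,10-trien-8-yl 3-[(tert-butyldimethylsilyl)oxy]-4-methoxybenzoate F3. Intramolecular capture of F3 by the primary allylic hydroxyl comes back to the route at 17.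

Step 3. Chemoselectivity may be lost: osmylation of the dienyl dioxinone double bond could compete with that of the terminal alkene and lead to over-cleavage. The fallback selects the olefin by its nucleophilicity towards a peracid instead and sets out from 5. mCPBA (CH2Cl2, NaHCO3, 0 °C → rt) should epoxidise only the isolated terminal alkene to give 6-[(1E)-3,3-dimethyl-4-(oxiran-2-yl)but-1-en-1-yl]-2,2-dimethyl-4H-1,3-dioxin-4-one F4, racemic at the new centre, which is lost in the next operation. Periodic acid (H5IO6, THF/H2O, 0 °C) then cleaves the terminal epoxide to the aldehyde and formaldehyde and comes back to the route at 6.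

Further compounds
F1 | step 9 | (6E,10S)-8,8,12-trimethyl-5-oxotrideca-1,6,12-trien-10-yl 3-[(tert-butyldimethylsilyl)oxy]-4-methoxybenzoate | C=CCCC(=O)/C=C/C(C)(C)C[C@@H](OC(=O)c1ccc(OC)c(O[Si](C)(C)C(C)(C)C)c1)CC(C)=C
F2 | step 8 | (1E,5S)-1-(2,2-dimethyl-4-oxo-4H-1,3-dioxin-6-yl)-9-hydroxy-3,3,7-trimethylnona-1,7-dien-5-yl 3-[(tert-butyldimethylsilyl)oxy]-4-methoxybenzoate (7E/7Z mixture) | CC1(C)OC(=O)C=C(/C=C/C(C)(C)C[C@@H](OC(=O)c2ccc(OC)c(O[Si](C)(C)C(C)(C)C)c2)CC(C)=CCO)O1
F3 | step 8 | (4E,8S)-12-hydroxy-6,6,10-trimethyl-1,3-dioxododeca-1,4,10-trien-8-yl 3-[(tert-butyldimethylsilyl)oxy]-4-methoxybenzoate (acylketene, not isolated) | O=C=CC(=O)/C=C/C(C)(C)C[C@@H](OC(=O)c1ccc(OC)c(O[Si](C)(C)C(C)(C)C)c1)CC(C)=CCO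
F4 | step 3 | 6-[(1E)-3,3-dimethyl-4-(oxiran-2-yl)but-1-en-1-yl]-2,2-dimethyl-4H-1,3-dioxin-4-one (racemic) | CC1(C)OC(=O)C=C(/C=C/C(C)(C)CC2CO2)O1
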